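**Retrosynthetic overview**

1. The target is a dibenzo[b,f]oxepine whose C10=C11 double bond is also the enol ether of a dihydropyran fused to a 2,6,6-trimethylbicyclo[3.2.0]heptane. The last disconnections are the pyran C10–O bond (cyclodehydration of a tertiary alcohol onto a C10 ketone) and the C11–ring A bond (palladium-catalysed ketone α-arylation, which closes the oxepine).
2. The strategy rests on ring B: a benzene ring that carries C10 on one carbon, the oxepine oxygen O5 on the adjacent carbon and the hydroxyl para to C10. This 1-acyl-2-aryloxy-4-hydroxy pattern is what a 1-methoxy-3-siloxydiene and an ynone bearing the ether oxygen on its β-carbon give after [4+2] addition and loss of methanol.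
3. The aryloxy ynone comes from a lithium aryloxyacetylide (ring A phenol plus trichloroethylene) and a bicyclic Weinreb amide.
4. The bicycle comes from (R)-linalool: hydroformylation, oxidation and dehydrogenation give a butenolide, an intramolecular [2+2] photocycloaddition sets the three remaining stereocentres from the linalool carbinol carbon, and a lactol Wittig homologation gives the δ-lactone.
5. Ring order: cyclopentane and cyclobutane together (step 4); ring A is bought; ring B (step 15); oxepine (step 17); dihydropyran (step 18).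

Key step: step 15

Remark on locants: O5, C10 and C11 follow dibenzo[b,f]oxepine numbering (C10 bears ring B and the pyran oxygen, C11 bears ring A). C1–C7 refer to the bicyclo[3.2.0]heptane unit: C1/C5 ring fusion, C2 the oxygenated quaternary carbon, C6 the CMe2 carbon, C7 the carbon bearing the side chain. In every bicyclic compound the ring fusion is cis, and the oxygen on C2 and the side chain on C7 lie on the concave face.
Remark on the chemistry: (R)-linalool is used at its commercial enantiomeric purity; its carbinol carbon is never a reacting centre.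

**Route**

Step 1
Reactants: 1 (R)-linalool
Product: 3 (5R)-5-methyl-5-(4-methylpent-3-en-1-yl)oxolan-2-ol (both anomers), via (R)-4-hydroxy-4,8-dimethylnon-7-enal 2 (not isolated)
Conditions: Rh(acac)(CO)2 (0.5 mol%), PPh3 (5 mol%), CO/H2 (1:1, 20 bar), toluene, 60 °C
Reagents that add atoms: carbon monoxide, [C-]#[O+]
Why: Rhodium-catalysed hydroformylation takes the monosubstituted vinyl group in preference to the trisubstituted alkene and is linear next to the quaternary carbon, and the γ-hydroxy aldehyde closes to the five-membered lactol without touching the carbinol stereocentre.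

Step 2
Reactants: 3 (5R)-5-methyl-5-(4-methylpent-3-en-1-yl)oxolan-2-ol
Product: 4 (R)-5-methyl-5-(4-methylpent-3-en-1-yl)oxolan-2-one
Conditions: TEMPO (10 mol%), PhI(OAc)2, CH2Cl2, rt
Reagents that add atoms: none
Why: Oxoammonium-mediated oxidation of a lactol to the lactone, which should leave the trisubstituted alkene alone.

Step 3
Reactants: 4 (R)-5-methyl-5-(4-methylpent-3-en-1-yl)oxolan-2-one
Product: 7 (R)-5-methyl-5-(4-methylpent-3-en-1-yl)furan-2(5H)-one, via α-phenylselanyl lactone 5 (not isolated), via selenoxide 6 (not isolated)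
Conditions: LiN(iPr)2, THF, −78 °C; PhSeBr; then H2O2 (30%), pyridine, 0 °C to rt
Reagents that add atoms: none
Why: Selenoxide syn-elimination: the lactone enolate is selenenylated at its only α-carbon and the selenoxide eliminates into the ring near room temperature, with pyridine suppressing epoxidation of the side-chain alkene by selenium peroxy acids.

Step 4
Reactants: 7 (R)-5-methyl-5-(4-methylpent-3-en-1-yl)furan-2(5H)-one
Product: 8 tricyclic γ-lactone (lactone bridging the C2 oxygen and a carbonyl carbon on C7 of the 2,6,6-trimethylbicyclo[3.2.0]heptane; all three rings cis-fused at C1)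
Conditions: hν (300 nm, Pyrex), acetone/MeCN 1:4, degassed, 0.01 M, rt
Reagents that add atoms: none
Why: Triplet-sensitised intramolecular enone–alkene [2+2] photocycloaddition with the butenolide as the enone: 1,5-closure between the butenolide β-carbon and the internal alkene carbon forms the cyclopentane, the 1,4-diradical closes the cyclobutane, and the two-carbon tether on the quaternary carbon reaches only one face of the planar butenolide, so C1, C5 and C7 are set by the linalool-derived carbon.

Step 5
Reactants: 8 tricyclic γ-lactone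
Product: 9 tricyclic γ-lactol (both anomers)
Conditions: iBu2AlH, CH2Cl2, −78 °C; aq. potassium sodium tartrate
Reagents that add atoms: none
Why: Low-temperature iBu2AlH reduction of a γ-lactone stops at the aluminium hemiacetal, which gives the lactol on work-up.

Step 6
Reactants: 9 tricyclic γ-lactol
Product: 10 (1R,2R,5S)-7-(2-methoxyethenyl)-2,6,6-trimethylbicyclo[3.2.0]heptan-2-ol (E/Z mixture; side chain on C7 cis to C2)
Conditions: MeOCH2PPh3Cl (3 equiv), KN(SiMe3)2 (3 equiv), THF, 0 °C to rt
Reagents that add atoms: (methoxymethyl)triphenylphosphonium chloride, COC[P+](c1ccccc1)(c1ccccc1)c1ccccc1.[Cl-]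
Why: Wittig one-carbon homologation of the ring-opened hydroxy aldehyde; the excess non-stabilised ylide should react fast enough at 0 °C that the aldehyde-bearing C7 does not epimerise.

Step 7
Reactants: 10 hydroxy enol ether
Product: 12 tricyclic δ-lactone (six-membered lactone O–C(=O)–CH2–C7–C1–C2), via tricyclic δ-lactol 11 (not isolated)
Conditions: 1 M HCl, acetone, rt; then Jones reagent (CrO3, H2SO4, H2O), 0 °C
Reagents that add atoms: water, O
Why: Acid hydrolysis of the enol ether gives the homologous aldehyde, which the cis tertiary alcohol traps as the six-membered lactol, and Jones oxidation converts this to the δ-lactone, in which C7 is β to the carbonyl and configurationally safe.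

Step 8
Reactants: 12 tricyclic δ-lactone
Product: 13 N-methoxy-N-methyl-2-[(1R,2R,5S,7R)-2-hydroxy-2,6,6-trimethylbicyclo[3.2.0]heptan-7-yl]acetamide
Conditions: Me(MeO)NH·HCl, AlMe3, CH2Cl2, 0 °C to rt
Reagents that add atoms: N,O-dimethylhydroxylamine hydrochloride, CNOC.Cl
Why: Weinreb aminolysis of a lactone by the aluminium amide; the tertiary alcohol stays bound as its aluminium alkoxide until work-up and so cannot re-close.

Step 9
Reactants: 13 hydroxy Weinreb amide
Product: 14 N-methoxy-N-methyl-2-[(1R,2R,5S,7R)-2,6,6-trimethyl-2-(triethylsilyloxy)bicyclo[3.2.0]heptan-7-yl]acetamide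
Conditions: TESOTf, 2,6-lutidine, CH2Cl2, −78 to 0 °C
Reagents that add atoms: triethylsilyl trifluoromethanesulfonate, CC[Si](CC)(CC)OS(=O)(=O)C(F)(F)F
Why: Silyl triflate/lutidine silylation of a hindered tertiary alcohol, which also rules out relactonisation.

Step 10
Reactants: 15 4-chlorobenzene-1,3-diol
Product: 16 2-chloro-5-(triisopropylsilyloxy)phenol
Conditions: TIPSCl (1.0 equiv), imidazole, CH2Cl2/DMF, 0 °C
Reagents that add atoms: chlorotriisopropylsilane, CC(C)[Si](Cl)(C(C)C)C(C)C
Why: The bulky silyl chloride should go to the hydroxyl para to chlorine, which has no ortho substituent, rather than to the hydroxyl flanked by chlorine, and one equivalent at 0 °C limits bis-silylation.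

Step 11
Reactants: 16 2-chloro-5-(triisopropylsilyloxy)phenol
Product: 17 4-bromo-2-chloro-5-(triisopropylsilyloxy)phenol
Conditions: NBS, MeCN, 0 °C
Reagents that add atoms: N-bromosuccinimide, O=C1CCC(=O)N1Br
Why: Electrophilic aromatic bromination para to the free hydroxyl and ortho to the silyloxy group, the only doubly activated position that is not shielded between the two oxygens.

Step 12
Reactants: 17 4-bromo-2-chloro-5-(triisopropylsilyloxy)phenol
Product: 18 2-chloro-4-(3-methylbut-2-en-1-yl)-5-(triisopropylsilyloxy)phenol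
Conditions: Pd(PPh3)4 (5 mol%), DMF, 90 °C
Reagents that add atoms: tributyl(3-methylbut-2-en-1-yl)stannane, CCCC[Sn](CCCC)(CCCC)CC=C(C)C
Why: Stille coupling of the aryl bromide with the prenylstannane, which transfers the linear prenyl group, while the aryl chloride does not undergo oxidative addition with this catalyst.

Step 13
Reactants: 18 2-chloro-4-(3-methylbut-2-en-1-yl)-5-(triisopropylsilyloxy)phenol; 19 trichloroethene
Product: 20 (E)-1,2-dichlorovinyl ether of phenol 18
Conditions: K2CO3 (anhydrous), DMF, 60 °C
Reagents that add atoms: none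
Why: Base-mediated anti addition of the phenoxide to dichloroacetylene formed in situ from trichloroethene gives the (E)-1,2-dichlorovinyl ether, the standard ynol ether precursor.

Step 14
Reactants: 20 (E)-1,2-dichlorovinyl aryl ether; 14 silylated Weinreb amide
Product: 24 aryloxy ynone (4-aryloxybut-3-yn-2-one bearing the C7 carbon of the silylated bicycle on C1), via aryl chloroethynyl ether 21 (not isolated), via lithium aryloxyacetylide 22 (not isolated), via lithium hemiaminal adduct 23 (not isolated)
Conditions: n-BuLi (2.1 equiv per 20), THF, −78 to −40 °C; then 14 (0.7 equiv), −78 to −20 °C; pH 7 buffer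
Reagents that add atoms: none
Why: n-BuLi removes the vinyl proton with loss of chloride and then exchanges the remaining alkynyl chlorine, and the resulting lithium aryloxyacetylide acylates once on the Weinreb amide because the chelated tetrahedral adduct survives until the quench.

Step 15
Reactants: 24 aryloxy ynone; 25 Danishefsky's diene (trans-1-methoxy-3-trimethylsiloxybuta-1,3-diene)
Product: 28 2-aryloxy-4-hydroxyphenyl ketone (ring B formed), via cyclohexa-1,4-diene cycloadduct 26 (not isolated), via aryl trimethylsilyl ether 27 (not isolated)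
Conditions: 25 (3 equiv), toluene, 100 °C, sealed tube; then 0.1 M HCl, THF, 0 °C
Reagents that add atoms: none
Why: In a thermal, concerted but asynchronous [4+2] cycloaddition the unsubstituted diene terminus (largest HOMO coefficient) bonds to the aryloxy-bearing β-carbon of the ynone (largest LUMO coefficient, the carbon at which nucleophiles attack β-oxy ynones) and the methoxy-bearing carbon bonds to the α-carbon; the closest known reaction is the benzannulation of Danishefsky's diene with alkynyl ketones. Ring B closes as a six-membered carbocycle in the cycloaddition mode with two new C–C bonds, and the 1,4-cyclohexadiene 26 aromatises by 1,4-elimination of methanol, after which the brief dilute acid hydrolyses the aryl trimethylsilyl ether 27. No stereocentre is formed and the four existing ones are remote from the reacting carbons. The step needs regioselectivity (hydroxyl para and aryloxy ortho to the ketone), which the matched polarisation of diene and ynone secures, and chemoselectivity for the triple bond, which holds because the electron-rich prenyl alkene is no dienophile for an electron-rich diene. An aryloxy group donates less into the triple bond than an alkoxy group, so the ynone should remain a competent dienophile at about 100 °C, and the tertiary triethylsilyl and aryl triisopropylsilyl ethers should survive the work-up.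

Step 16
Reactants: 28 2-aryloxy-4-hydroxyphenyl ketone
Product: 29 2-aryloxy-4-(triisopropylsilyloxy)phenyl ketone
Conditions: TIPSCl, imidazole, DMF, rt
Reagents that add atoms: chlorotriisopropylsilane, CC(C)[Si](Cl)(C(C)C)C(C)C
Why: Imidazole-mediated silylation of the acidic para-acylphenol keeps a phenoxide out of the palladium enolate chemistry that follows.

Step 17
Reactants: 29 2-aryloxy-4-(triisopropylsilyloxy)phenyl ketone
Product: 30 dibenzo[b,f]oxepin-10(11H)-one bearing the bicycle on C11 (C11 epimers)
Conditions: Pd2(dba)3 (5 mol%), XPhos (12 mol%), NaOtBu, toluene, 90 °C, 0.02 M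
Reagents that add atoms: none
Why: Palladium-catalysed intramolecular α-arylation of a ketone enolate: the bulky electron-rich biaryl phosphine enables oxidative addition of zerovalent palladium into the aryl chloride, the CH2 group is the only enolisable position, and C–C reductive elimination closes the seven-membered ring, the new C11 stereocentre being destroyed in the next step.

Step 18
Reactants: 30 dibenzoxepinone
Product: 33 bis(triisopropylsilyl) ether of the target, via hydroxy ketone 31 (not isolated), via cyclic hemiketal 32 (not isolated)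
Conditions: p-TsOH·H2O (0.2 equiv), MeOH/CH2Cl2, rt; then toluene, 4 Å MS, 70 °C
Reagents that add atoms: none
Why: Acidic methanolysis removes the tertiary triethylsilyl ether, the freed hydroxyl adds to the C10 ketone to form the six-membered hemiketal, and acid-catalysed loss of water through the ring-B-stabilised oxocarbenium ion with proton loss from C11 gives the conjugated enol ether, the silyl groups on both phenols preventing acid-induced chroman formation with the prenyl group.

Step 19
Reactants: 33 bis(triisopropylsilyl) ether of the target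
Product: 34 target compound CNP0185814.1
Conditions: Bu4NF, THF, 0 °C; aq. NH4Cl
Reagents that add atoms: none
Why: Fluoride cleaves both aryl silyl ethers under non-acidic conditions that leave the enol ether and the prenylphenol untouched.

**Compound list**

1 | (R)-linalool | CC(C)=CCC[C@@](C=C)(C)O | starting material
2 | (R)-4-hydroxy-4,8-dimethylnon-7-enal | CC(C)=CCC[C@@](C)(O)CCC=O | intermediate (not isolated)
3 | (5R)-5-methyl-5-(4-methylpent-3-en-1-yl)oxolan-2-ol | CC(C)=CCC[C@]1(C)CCC(O)O1 | intermediate
4 | (R)-5-methyl-5-(4-methylpent-3-en-1-yl)oxolan-2-one | CC(C)=CCC[C@]1(C)CCC(=O)O1 | intermediate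
5 | α-phenylselanyl lactone (epimers at C3) | CC(C)=CCC[C@]1(C)CC([Se]c2ccccc2)C(=O)O1 | intermediate (not isolated)
6 | selenoxide of 5 | CC(C)=CCC[C@]1(C)CC([Se](=O)c2ccccc2)C(=O)O1 | intermediate (not isolated)
7 | (R)-5-methyl-5-(4-methylpent-3-en-1-yl)furan-2(5H)-one | CC(C)=CCC[C@]1(C)C=CC(=O)O1 | intermediate
8 | tricyclic γ-lactone | O=C1[C@@H]2[C@H]3[C@H](CC[C@@]3(C)O1)C2(C)C | intermediate
9 | tricyclic γ-lactol (anomers) | OC1[C@@H]2[C@H]3[C@H](CC[C@@]3(C)O1)C2(C)C | intermediate
10 | (1R,2R,5S)-7-(2-methoxyethenyl)-2,6,6-trimethylbicyclo[3.2.0]heptan-2-ol (E/Z) | COC=C[C@@H]1[C@H]2[C@H](CC[C@@]2(C)O)C1(C)C | intermediate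
11 | tricyclic δ-lactol | OC1C[C@@H]2[C@H]3[C@H](CC[C@@]3(C)O1)C2(C)C | intermediate (not isolated)
12 | tricyclic δ-lactone | O=C1C[C@@H]2[C@H]3[C@H](CC[C@@]3(C)O1)C2(C)C | intermediate
13 | N-methoxy-N-methyl-2-[(1R,2R,5S,7R)-2-hydroxy-2,6,6-trimethylbicyclo[3.2.0]heptan-7-yl]acetamide | CON(C)C(=O)C[C@@H]1[C@H]2[C@H](CC[C@@]2(C)O)C1(C)C | intermediate
14 | N-methoxy-N-methyl-2-[(1R,2R,5S,7R)-2,6,6-trimethyl-2-(triethylsilyloxy)bicyclo[3.2.0]heptan-7-yl]acetamide | CON(C)C(=O)C[C@@H]1[C@H]2[C@H](CC[C@@]2(C)O[Si](CC)(CC)CC)C1(C)C | intermediate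
15 | 4-chlorobenzene-1,3-diol | Oc1ccc(Cl)c(O)c1 | starting material
16 | 2-chloro-5-(triisopropylsilyloxy)phenol | Oc1cc(O[Si](C(C)C)(C(C)C)C(C)C)ccc1Cl | intermediate
17 | 4-bromo-2-chloro-5-(triisopropylsilyloxy)phenol | Oc1cc(O[Si](C(C)C)(C(C)C)C(C)C)c(Br)cc1Cl | intermediate
18 | 2-chloro-4-(3-methylbut-2-en-1-yl)-5-(triisopropylsilyloxy)phenol | CC(C)=CCc1cc(Cl)c(O)cc1O[Si](C(C)C)(C(C)C)C(C)C | intermediate
19 | trichloroethene | ClC=C(Cl)Cl | starting material
20 | (E)-1,2-dichlorovinyl ether of 18 | CC(C)=CCc1cc(Cl)c(O/C(Cl)=C\Cl)cc1O[Si](C(C)C)(C(C)C)C(C)C | intermediate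
21 | aryl chloroethynyl ether | CC(C)=CCc1cc(Cl)c(OC#CCl)cc1O[Si](C(C)C)(C(C)C)C(C)C | intermediate (not isolated)
22 | lithium aryloxyacetylide | CC(C)=CCc1cc(Cl)c(OC#C[Li])cc1O[Si](C(C)C)(C(C)C)C(C)C | intermediate (not isolated)
23 | lithium hemiaminal adduct | CC(C)=CCc1cc(Cl)c(OC#CC(O[Li])(N(C)OC)C[C@@H]2[C@H]3[C@H](CC[C@@]3(C)O[Si](CC)(CC)CC)C2(C)C)cc1O[Si](C(C)C)(C(C)C)C(C)C | intermediate (not isolated)
24 | aryloxy ynone | CC(C)=CCc1cc(Cl)c(cc1O[Si](C(C)C)(C(C)C)C(C)C)OC#CC(=O)C[C@@H]1[C@H]2[C@H](CC[C@@]2(C)O[Si](CC)(CC)CC)C1(C)C | intermediate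
25 | Danishefsky's diene | CO/C=C/C(=C)O[Si](C)(C)C | starting material
26 | cyclohexa-1,4-diene cycloadduct (CH–OMe epimers) | CC(C)=CCc1cc(Cl)c(cc1O[Si](C(C)C)(C(C)C)C(C)C)OC1=C(C(=O)C[C@@H]2[C@H]3[C@H](CC[C@@]3(C)O[Si](CC)(CC)CC)C2(C)C)C(OC)C=C(O[Si](C)(C)C)C1 | intermediate (not isolated)
27 | aryl trimethylsilyl ether | CC(C)=CCc1cc(Cl)c(cc1O[Si](C(C)C)(C(C)C)C(C)C)Oc1cc(O[Si](C)(C)C)ccc1C(=O)C[C@@H]1[C@H]2[C@H](CC[C@@]2(C)O[Si](CC)(CC)CC)C1(C)C | intermediate (not isolated)
28 | 2-aryloxy-4-hydroxyphenyl ketone | CC(C)=CCc1cc(Cl)c(cc1O[Si](C(C)C)(C(C)C)C(C)C)Oc1cc(O)ccc1C(=O)C[C@@H]1[C@H]2[C@H](CC[C@@]2(C)O[Si](CC)(CC)CC)C1(C)C | intermediate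
29 | 2-aryloxy-4-(triisopropylsilyloxy)phenyl ketone | CC(C)=CCc1cc(Cl)c(cc1O[Si](C(C)C)(C(C)C)C(C)C)Oc1cc(O[Si](C(C)C)(C(C)C)C(C)C)ccc1C(=O)C[C@@H]1[C@H]2[C@H](CC[C@@]2(C)O[Si](CC)(CC)CC)C1(C)C | intermediate
30 | dibenzoxepinone (C11 epimers) | CC(C)=CCc1cc2c(cc1O[Si](C(C)C)(C(C)C)C(C)C)Oc1cc(O[Si](C(C)C)(C(C)C)C(C)C)ccc1C(=O)C2[C@@H]1[C@H]2[C@H](CC[C@@]2(C)O[Si](CC)(CC)CC)C1(C)C | intermediate
31 | hydroxy ketone | CC(C)=CCc1cc2c(cc1O[Si](C(C)C)(C(C)C)C(C)C)Oc1cc(O[Si](C(C)C)(C(C)C)C(C)C)ccc1C(=O)C2[C@@H]1[C@H]2[C@H](CC[C@@]2(C)O)C1(C)C | intermediate (not isolated)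
32 | cyclic hemiketal | CC(C)=CCc1cc2c(cc1O[Si](C(C)C)(C(C)C)C(C)C)Oc1cc(O[Si](C(C)C)(C(C)C)C(C)C)ccc1C1(O)C2[C@@H]2[C@H]3[C@H](CC[C@@]3(C)O1)C2(C)C | intermediate (not isolated)
33 | bis(triisopropylsilyl) ether of the target | CC(C)=CCc1cc2c(cc1O[Si](C(C)C)(C(C)C)C(C)C)Oc1cc(O[Si](C(C)C)(C(C)C)C(C)C)ccc1C1=C2[C@@H]2[C@H]3[C@H](CC[C@@]3(C)O1)C2(C)C | intermediate
34 | CNP0185814.1 | CC(C)=CCc1cc2c(cc1O)Oc1cc(O)ccc1C1=C2[C@@H]2[C@H]3[C@H](CC[C@@]3(C)O1)C2(C)C | target

**Step count and risks**

Total step count: 19. Longest linear sequence: 15 (steps 1–9, then 14–19); the ring A branch is steps 10–13.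

Steps most likely to fail:

1. Step 15. The donor-substituted triple bond may add the diene too slowly, so that thermal decomposition or hydration of the aryloxy ynone and polymerisation of the diene take over. Fallback: ring B is bought with its oxygen pattern in place and joined by acylation and SNAr chemistry, setting out from Weinreb amide 14 and phenol 18. Commercial 4-bromo-3-fluorophenol is silylated (TIPSCl, imidazole) to (4-bromo-3-fluorophenoxy)triisopropylsilane F1. Bromine–magnesium exchange (iPrMgCl·LiCl, THF, −15 °C) gives [2-fluoro-4-(triisopropylsilyloxy)phenyl]magnesium chloride F2, which acylates 14 to the 2-fluoro-4-(triisopropylsilyloxy)phenyl ketone F3. The fluoride, activated by the ortho acyl group, is displaced by the potassium salt of 18 (K2CO3, DMSO, 70 °C) to give diaryl ether 29, where the route is rejoined before step 17.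

2. Step 17. Oxidative addition into the electron-rich, ortho-oxygenated aryl chloride may be slow, and reduction of the C–Cl bond or intermolecular coupling may outrun closure of the seven-membered ring at the hindered α-carbon. Fallback: the same C11–aryl bond is closed without palladium by a photostimulated SRN1 reaction, setting out from 29. Its potassium enolate (KOtBu, liquid NH3/THF, −33 °C) is irradiated at 350 nm; electron transfer to the aryl chloride, loss of chloride and capture of the aryl radical by the tethered enolate give 30 directly, so no new compound is made.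

3. Step 14. Addition of the acetylide to the β-branched Weinreb amide may be slow, and warming to compensate invites early collapse of the tetrahedral adduct with a second addition, or attack of residual n-BuLi on the ynol ether. Fallback: the ketone is reached through the aldehyde, setting out from 14. iBu2AlH (THF, −78 °C) gives 2-[(1R,2R,5S,7R)-2,6,6-trimethyl-2-(triethylsilyloxy)bicyclo[3.2.0]heptan-7-yl]acetaldehyde F4. Lithium aryloxyacetylide 22 adds at −78 °C to give the propargylic alcohol F5 (both carbinol epimers), and MnO2 (CH2Cl2, rt) oxidises it to ynone 24, where the route continues.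

**Further compounds**

F1 | step 15 | (4-bromo-3-fluorophenoxy)triisopropylsilane | CC(C)[Si](Oc1ccc(Br)c(F)c1)(C(C)C)C(C)C
F2 | step 15 | [2-fluoro-4-(triisopropylsilyloxy)phenyl]magnesium chloride | CC(C)[Si](Oc1ccc([Mg]Cl)c(F)c1)(C(C)C)C(C)C
F3 | step 15 | 2-fluoro-4-(triisopropylsilyloxy)phenyl ketone of the silylated bicycle | CC(C)[Si](Oc1ccc(C(=O)C[C@@H]2[C@H]3[C@H](CC[C@@]3(C)O[Si](CC)(CC)CC)C2(C)C)c(F)c1)(C(C)C)C(C)C
F0 | step 17 | none | none
F4 | step 14 | 2-[(1R,2R,5S,7R)-2,6,6-trimethyl-2-(triethylsilyloxy)bicyclo[3.2.0]heptan-7-yl]acetaldehyde | O=CC[C@@H]1[C@H]2[C@H](CC[C@@]2(C)O[Si](CC)(CC)CC)C1(C)C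
F5 | step 14 | propargylic alcohol (carbinol epimers) | CC(C)=CCc1cc(Cl)c(cc1O[Si](C(C)C)(C(C)C)C(C)C)OC#CC(O)C[C@@H]1[C@H]2[C@H](CC[C@@]2(C)O[Si](CC)(CC)CC)C1(C)C
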